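**Remark:** the SMILES defines both flavan units as constitutionally identical and both (2R,3S) (2,3-trans), so the target is treated as twofold symmetric; compounds 1, 2 and 6 are taken as catalogue materials.

## Retrosynthetic overview

1. The target consists of two identical (2R,3S)-flavan-3-ol halves joined by one oxygen between the C3' atoms of the two rings B, so both halves are built at once on a symmetric diaryl ether core (two-directional).
2. Key disconnection, made twice: C4–C4a and O1–C2 of each ring C, giving 3,5-bis(benzyloxy)phenol (ring A with the future O1) and a trans-β-aryl-α,β-epoxy aldehyde (CHO = C4, oxirane = C3/C2). The annulation gives a flavan-3,4-diol, the leucoanthocyanidin level from which plants reach catechins, and the extra C4–OH is then reduced off.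
3. Enabling feature: ring A is a phloroglucinol ring (O1, O5 and O7 mutually meta), so C4a is a strongly nucleophilic carbon ortho to the oxygen that becomes O1. The chain C4–C3(OH)–C2 ends in a C2 that is benzylic to ring B and para to O4', so aldehyde carbon, oxirane CH–O and benzylic oxirane carbon map onto C4, C3 and C2.
4. The bis(epoxy aldehyde) comes from the symmetric dialdehyde by double Wittig homologation and double catalyst-controlled epoxidation; the dialdehyde comes from an Ullmann diaryl ether coupling of two 4-benzyloxybenzaldehydes.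
5. Ring order: rings B are joined first, rings A enter preformed, both rings C close last (step 4); C4 deoxygenation and hydrogenolysis of six benzyl ethers finish the route.

Key step: step 4

## Route

Step 1
Reactants: 1 4-(benzyloxy)-3-hydroxybenzaldehyde; 2 4-(benzyloxy)-3-bromobenzaldehyde
Product: 3 3,3'-oxybis[4-(benzyloxy)benzaldehyde]
Conditions: CuI (20 mol%), N,N-dimethylglycine hydrochloride (60 mol%), Cs2CO3 (2 equiv), 1,4-dioxane, 100 °C
Reagents that add atoms: none
Why: Ullmann diaryl ether coupling under CuI/amino acid catalysis joins a phenol to an aryl bromide, tolerates aldehydes and ortho-alkoxy groups, and creates no stereocentre.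

Step 2
Reactants: 3 3,3'-oxybis[4-(benzyloxy)benzaldehyde]
Product: 4 (2E,2'E)-3,3'-[oxybis(4-(benzyloxy)-3,1-phenylene)]bis(prop-2-enal)
Conditions: Ph3P=CHCHO (2.5 equiv), toluene, 90 °C
Reagents that add atoms: (triphenylphosphoranylidene)acetaldehyde, O=CC=P(c1ccccc1)(c1ccccc1)c1ccccc1
Why: Wittig olefination with the stabilised formyl ylide extends each aryl aldehyde by two carbons to the (E)-enal, both ends reacting in the same flask.

Step 3
Reactants: 4 (2E,2'E)-3,3'-[oxybis(4-(benzyloxy)-3,1-phenylene)]bis(prop-2-enal)
Product: 5 (2R,3S,2'R,3'S)-3,3'-[oxybis(4-(benzyloxy)-3,1-phenylene)]bis(oxirane-2-carbaldehyde)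
Conditions: 35% aq. H2O2 (2.6 equiv), (R)-2-{bis[3,5-bis(trifluoromethyl)phenyl](trimethylsilyloxy)methyl}pyrrolidine (20 mol%), CH2Cl2, rt; crude product filtered through Et3N-deactivated silica and used at once
Reagents that add atoms: hydrogen peroxide, OO
Why: Iminium–enamine organocatalytic epoxidation of enals (diarylprolinol silyl ether catalysis): hydroperoxide adds to the β-carbon of the iminium ion on the face left open by the diarylsilyloxymethyl group and the enamine closes the trans-oxirane, so the catalyst sets both oxirane carbons as (2R,3S) at each end, and because the two ends react independently the minor sense should be diverted mainly into a meso diastereomer that is removed downstream.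

Step 4
Reactants: 5 (2R,3S,2'R,3'S)-3,3'-[oxybis(4-(benzyloxy)-3,1-phenylene)]bis(oxirane-2-carbaldehyde); 6 3,5-bis(benzyloxy)phenol
Product: 9 (2R,3S,2'R,3'S)-2,2'-[oxybis(4-(benzyloxy)-3,1-phenylene)]bis[5,7-bis(benzyloxy)chromane-3,4-diol] (C4 epimers), via aryloxytitanium triisopropoxide 7 (not isolated), via ortho-hydroxyalkylated bis-epoxide 8 (not isolated)
Conditions: 6 (2.3 equiv), Ti(OiPr)4 (2.3 equiv), toluene, rt, i-PrOH removed in vacuo; then 5, CH2Cl2, −20 °C to rt; aq. NaHCO3
Reagents that add atoms: none
Why: Proposed new method: each aryloxytitanium unit 7 binds one aldehyde of 5 and delivers its ortho carbon to the carbonyl carbon through a six-membered cyclic transition state, which forms C4–C4a and leaves the new C4 alkoxide on titanium beside the oxirane (8); the closest known reaction type is the ortho-specific hydroxyalkylation of titanium and magnesium phenoxides by aldehydes, known for alpha-alkoxy aldehydes but not for alpha,beta-epoxy aldehydes. The titanium-bound 2,3-epoxy alcohol so formed is then opened at the carbon remote from the carbinol, here the benzylic C2 para to the 4'-benzyloxy group, by the neighbouring phenolic oxygen, in line with the Ti(OiPr)4-mediated C3-selective opening of 2,3-epoxy alcohols and with the acid-induced closure of 2-(3-aryloxiranylmethyl)phenols to trans-flavan-3-ols; this forms O1–C2. Each ring C closes in the 6-endo-tet mode by epoxide opening, the 5-exo alternative at C3 being disfavoured because C2 is benzylic and donor-stabilised and because titanium directs attack away from the carbinol. C2 is set by inversion at the (S)-configured benzylic oxirane carbon and C3 is carried over untouched from the oxirane, which together give the (2R,3S) trans arrangement, while the C4 carbinol centre needs no control because step 5 removes it. The step needs ortho-carbon attack instead of oxygen or para-carbon attack, secured by the free OH of 6 that anchors titanium next to the reacting carbon, and it needs one annulation per phenol, secured because that oxygen is used up as O1. Should the phenolic oxygen open the oxirane before the carbon attacks the aldehyde, the tethered aldehyde would close by the same ortho attack and the two orders converge on 9.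

Step 5
Reactants: 9 (2R,3S,2'R,3'S)-2,2'-[oxybis(4-(benzyloxy)-3,1-phenylene)]bis[5,7-bis(benzyloxy)chromane-3,4-diol] (C4 epimers)
Product: 10 (2R,3S,2'R,3'S)-2,2'-[oxybis(4-(benzyloxy)-3,1-phenylene)]bis[5,7-bis(benzyloxy)chroman-3-ol]
Conditions: Et3SiH (6 equiv), CF3CO2H (4 equiv), CH2Cl2 (high dilution), −40 °C; aq. NaHCO3
Reagents that add atoms: none
Why: Ionic hydrogenation: the C4–OH, benzylic to a ring that carries O1, O5 and O7 ortho and para, ionises under mild acid to a quinone-methide-type cation that the silane reduces to CH2 (the chemical counterpart of the leucoanthocyanidin reductase step), which merges all C4 epimers into one compound and leaves C2 and C3 untouched.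

Step 6
Reactants: 10 (2R,3S,2'R,3'S)-2,2'-[oxybis(4-(benzyloxy)-3,1-phenylene)]bis[5,7-bis(benzyloxy)chroman-3-ol]
Product: 11 catechin-(3'-O-3''')-afzelechin, (2R,3S,2'R,3'S)-2,2'-[oxybis(4-hydroxy-3,1-phenylene)]bis(chromane-3,5,7-triol)
Conditions: H2 (1 atm), Pd(OH)2/C, THF/MeOH, rt
Reagents that add atoms: none
Why: Hydrogenolysis of the six benzyl aryl ethers over Pd(OH)2/C is the standard last step for benzylated flavan-3-ols and should leave the cyclic C2–O1 ether, the diaryl ether and all four stereocentres unchanged.

## Compound list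

1 | 4-(benzyloxy)-3-hydroxybenzaldehyde | O=Cc1ccc(OCc2ccccc2)c(O)c1 | starting material
2 | 4-(benzyloxy)-3-bromobenzaldehyde | O=Cc1ccc(OCc2ccccc2)c(Br)c1 | starting material
3 | 3,3'-oxybis[4-(benzyloxy)benzaldehyde] | O=Cc1ccc(OCc2ccccc2)c(Oc2cc(C=O)ccc2OCc2ccccc2)c1 | intermediate
4 | (2E,2'E)-3,3'-[oxybis(4-(benzyloxy)-3,1-phenylene)]bis(prop-2-enal) | O=C/C=C/c1ccc(OCc2ccccc2)c(Oc2cc(/C=C/C=O)ccc2OCc2ccccc2)c1 | intermediate
5 | (2R,3S,2'R,3'S)-3,3'-[oxybis(4-(benzyloxy)-3,1-phenylene)]bis(oxirane-2-carbaldehyde), both oxiranes trans | O=C[C@@H]1O[C@H]1c1ccc(OCc2ccccc2)c(Oc2cc([C@@H]3O[C@H]3C=O)ccc2OCc2ccccc2)c1 | intermediate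
6 | 3,5-bis(benzyloxy)phenol | Oc1cc(OCc2ccccc2)cc(OCc2ccccc2)c1 | starting material
7 | [3,5-bis(benzyloxy)phenoxy]titanium triisopropoxide | CC(C)O[Ti](OC(C)C)(OC(C)C)Oc1cc(OCc2ccccc2)cc(OCc2ccccc2)c1 | intermediate (not isolated)
8 | bis-epoxide in which each CHO of 5 has become CH(OH)–Ar, Ar = 2-hydroxy-4,6-bis(benzyloxy)phenyl; oxirane configuration as in 5, carbinol centres undefined; drawn as the free phenol/alcohol, present in the flask as its titanium alkoxide | OC(c1c(O)cc(OCc2ccccc2)cc1OCc1ccccc1)[C@@H]1O[C@H]1c1ccc(OCc2ccccc2)c(Oc2cc([C@@H]3O[C@H]3C(O)c3c(O)cc(OCc4ccccc4)cc3OCc3ccccc3)ccc2OCc2ccccc2)c1 | intermediate (not isolated)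
9 | (2R,3S,2'R,3'S)-2,2'-[oxybis(4-(benzyloxy)-3,1-phenylene)]bis[5,7-bis(benzyloxy)chromane-3,4-diol], C4 epimers | O(Cc1ccccc1)c1cc(OCc3ccccc3)c2c(c1)O[C@H](c1ccc(OCc3ccccc3)c(Oc3cc([C@H]4Oc5cc(OCc6ccccc6)cc(OCc6ccccc6)c5C(O)[C@@H]4O)ccc3OCc3ccccc3)c1)[C@@H](O)C2O | intermediate
10 | (2R,3S,2'R,3'S)-2,2'-[oxybis(4-(benzyloxy)-3,1-phenylene)]bis[5,7-bis(benzyloxy)chroman-3-ol], the hexa-O-benzyl ether of the target | O(Cc1ccccc1)c1cc(OCc3ccccc3)c2c(c1)O[C@H](c1ccc(OCc3ccccc3)c(Oc3cc([C@H]4Oc5cc(OCc6ccccc6)cc(OCc6ccccc6)c5C[C@@H]4O)ccc3OCc3ccccc3)c1)[C@@H](O)C2 | intermediate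
11 | catechin-(3'-O-3''')-afzelechin, (2R,3S,2'R,3'S)-2,2'-[oxybis(4-hydroxy-3,1-phenylene)]bis(chromane-3,5,7-triol) | Oc1cc(O)c2c(c1)O[C@H](c1ccc(O)c(Oc3cc([C@H]4Oc5cc(O)cc(O)c5C[C@@H]4O)ccc3O)c1)[C@@H](O)C2 | target

## Step count and risks

Total step count: 6. Longest linear sequence: 6 steps (1 and 2 to 11; 6 enters at step 4).

**Steps most likely to fail**

1. **Step 4 (proposed new method).** Isopropoxide or the arene carbon may attack the benzylic oxirane carbon before the aldehyde is engaged. The benzylic C–O bond may also ionise to an open cation, eroding the trans selectivity at C2, and the new C4 carbinol may condense further with a second phenoxide.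
 - Fallback (known chemistry, the two bonds made one after the other): it sets out from 5 and comes back at 10.
 - NaBH4 (MeOH/CH2Cl2, 0 °C) reduces both aldehydes to the bis(epoxy alcohol) F1.
 - The phenoxide of 6 (NaOH, H2O/dioxane, 70 °C) opens each aryl glycidol at the benzylic carbon with inversion, forming O1–C2 first and giving the bis(3-aryloxy-1,2-diol) F2.
 - Mitsunobu cyclodehydration (PPh3, DIAD, THF) closes each 1,2-diol through its primary hydroxyl, with retention at the secondary carbon, to the bis(terminal epoxide) F3.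
 - AuCl3/AgOTf-catalysed 6-endo epoxide–arene cyclisation (intramolecular Friedel–Crafts attack of the ring A ortho carbon on the terminal oxirane carbon, CH2Cl2, rt) then forms C4–C4a and gives 10 directly, with C4 already at the CH2 level.

2. **Step 3.** The electron-rich benzylic oxirane may open under adventitious acid or on silica during its formation and handling, and a slow iminium turnover with the donor-substituted enal may let an uncatalysed, unselective epoxidation compete.
 - Fallback: it sets out from 3 and comes back at 5, carrying the oxirane as a stable amide made under non-acidic conditions.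
 - Horner–Wadsworth–Emmons reaction of 3 with diethyl (2-morpholino-2-oxoethyl)phosphonate (LiCl, DBU, MeCN) gives the bis[(E)-cinnamoyl morpholine amide] F4.
 - Lanthanide–BINOL-catalysed nucleophilic epoxidation (Sm(OiPr)3, the BINOL enantiomer that delivers the (2R,3S)-oxirane, Ph3As=O, t-BuOOH, 4 Å MS, THF) gives the bis(epoxy morpholine amide) F5.
 - Partial reduction of both morpholine amides with NaAlH2(OCH2CH2OMe)2 (THF, −78 °C) releases 5 shortly before use.

3. **Step 5.** The C4 cation may be captured by ring A of a second molecule instead of by hydride (oligomerisation), or may lose the C3 proton towards a flavan-3-one; prolonged acid may also reopen ring C at C2.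
 - Fallback: it sets out from 9 and comes back at 11. The benzylic C4–OH groups are removed by heterogeneous hydrogenolysis together with the six benzyl ethers in one operation (H2, Pd(OH)2/C, EtOAc/MeOH, trace AcOH, rt), so no acid-generated free cation is involved and compound 10 is bypassed. This fallback makes no new compound (F0).

Further compounds
F1 | step 4 | {(2S,3S,2'S,3'S)-[oxybis(4-(benzyloxy)-3,1-phenylene)]bis(oxirane-3,2-diyl)}dimethanol, the bis(epoxy alcohol) from reduction of 5 | OC[C@@H]1O[C@H]1c1ccc(OCc2ccccc2)c(Oc2cc([C@@H]3O[C@H]3CO)ccc2OCc2ccccc2)c1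
F2 | step 4 | (2S,3R,2'S,3'R)-3,3'-[oxybis(4-(benzyloxy)-3,1-phenylene)]bis{3-[3,5-bis(benzyloxy)phenoxy]propane-1,2-diol} | c1ccccc1COc1cc(OCc2ccccc2)cc(c1)O[C@H](c1ccc(OCc2ccccc2)c(Oc2cc([C@@H](Oc3cc(OCc4ccccc4)cc(OCc4ccccc4)c3)[C@@H](O)CO)ccc2OCc2ccccc2)c1)[C@@H](O)CO
F3 | step 4 | bis(terminal epoxide): each half is (S)-2-{(R)-[3,5-bis(benzyloxy)phenoxy](aryl)methyl}oxirane on the diaryl ether core | c1ccccc1COc1cc(OCc2ccccc2)cc(c1)O[C@H](c1ccc(OCc2ccccc2)c(Oc2cc([C@@H](Oc3cc(OCc4ccccc4)cc(OCc4ccccc4)c3)[C@@H]3CO3)ccc2OCc2ccccc2)c1)[C@@H]1CO1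
F4 | step 3 | (2E,2'E)-3,3'-[oxybis(4-(benzyloxy)-3,1-phenylene)]bis[1-(morpholin-4-yl)prop-2-en-1-one] | O=C(/C=C/c1ccc(OCc2ccccc2)c(Oc2cc(/C=C/C(=O)N3CCOCC3)ccc2OCc2ccccc2)c1)N1CCOCC1
F5 | step 3 | (2R,3S,2'R,3'S)-bis(epoxy morpholine amide): {3,3'-[oxybis(4-(benzyloxy)-3,1-phenylene)]bis(oxirane-3,2-diyl)}bis(morpholin-4-ylmethanone) | O=C([C@@H]1O[C@H]1c1ccc(OCc2ccccc2)c(Oc2cc([C@@H]3O[C@H]3C(=O)N3CCOCC3)ccc2OCc2ccccc2)c1)N1CCOCC1
F0 | step 5 | none | none
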